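The C8–C9 bond of ring B is the disconnection on which the route rests. A samarium ketyl formed at the C9 ketone, which already carries the ketal-masked C11–C16 chain, adds 6-exo to C8 of an (E)-vinyl sulfone. This one operation closes ring B as a trans-decalin, sets C8 and C9, and creates the feature exploited: the C9 tertiary carbinol lying between quaternary C10 and C8, with the C8 substituent (latent C17 methyl) trans to the hydroxyl. The precursor is an enantiopure ring A cyclohexene (Δ2, C4 gem-dimethyl) bearing methyl and the keto side chain on C10 and, trans to that ketone, the 4-(phenylsulfonyl)but-3-enyl arm on C5; its two stereocentres come from a catalytic asymmetric Diels–Alder reaction.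

Key step: step 13

Remark: labdane numbering is used for all intermediates (ring A: C1–C5 and C10; ring B: C5–C10; side chain C11–C16; C17 on C8; C18 and C19 on C4; C20 on C10). The target is read as drawn: 5α-H, 10β-CH3, 9β-OH with the side chain 9α, 8α-CH3, 2α-OAc, 3α-OH, 13E. Compounds 9–17 are mixtures of C9 carbinol epimers, which is harmless because C9 becomes a ketone in step 11.

Step 1
Reactants: 1 pent-4-enal; 2 2-(triphenyl-λ5-phosphanylidene)propanal
Product: 3 (2E)-2-methylhepta-2,6-dienal
Conditions: PhMe, 80 °C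
Reagents that add atoms: none
Why: Wittig olefination with a stabilised formyl ylide should give the (E)-2-methyl enal, the geometry that later fixes the relative configuration of C5 and C10.

Step 2
Reactants: 4 but-3-en-2-one
Product: 5 2-(triisopropylsilyloxy)buta-1,3-diene
Conditions: i-Pr3SiOSO2CF3, Et3N, Et2O, 0 °C → rt
Reagents that add atoms: triisopropylsilyl trifluoromethanesulfonate, CC(C)[Si](OS(=O)(=O)C(F)(F)F)(C(C)C)C(C)C
Why: Soft enolisation and O-silylation of the methyl ketone should give the robust 2-silyloxy diene.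

Step 3
Reactants: 3 (2E)-2-methylhepta-2,6-dienal; 5 2-(triisopropylsilyloxy)buta-1,3-diene
Product: 6 (1S,6S)-6-(but-3-en-1-yl)-1-methyl-4-(triisopropylsilyloxy)cyclohex-3-ene-1-carbaldehyde (ring A; C10 methyl cis to the C5 butenyl chain)
Conditions: (R)-3,3-diphenyl-1-(2-methylphenyl)tetrahydro-1H,3H-pyrrolo[1,2-c][1,3,2]oxazaborole (20 mol%), (CF3SO2)2NH (18 mol%), CH2Cl2, −78 → −20 °C
Reagents that add atoms: none
Why: Oxazaborolidinium-catalysed enantioselective Diels–Alder reaction of an α-methyl enal with a 2-silyloxy diene: the silyloxy carbon ends para to C10, the E geometry is transferred suprafacially so that the C10 methyl and the C5 chain are cis, and the catalyst (aldehyde held by B–O and formyl C–H···O contacts, one face covered by a phenyl ring) should direct the diene to the Cα-si/Cβ-re face to give (1S,6S); the antipodal catalyst is equally available should the first run show the opposite sense.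

Step 4
Reactants: 6 (1S,6S)-6-(but-3-en-1-yl)-1-methyl-4-(triisopropylsilyloxy)cyclohex-3-ene-1-carbaldehyde; 7 2-(2-bromoethyl)-2-methyl-1,3-dioxolane
Product: 9 1-[(1S,6S)-6-(but-3-en-1-yl)-1-methyl-4-(triisopropylsilyloxy)cyclohex-3-en-1-yl]-3-(2-methyl-1,3-dioxolan-2-yl)propan-1-ol (C9 epimers), via Grignard reagent 8 (not isolated)
Conditions: 7, Mg, THF, 25 °C; then 6, −78 → 0 °C; aq NH4Cl
Reagents that add atoms: none
Why: Grignard 1,2-addition to the non-enolisable neopentyl aldehyde attaches C11–C13 and C16, the silyl enol ether being inert to the reagent; the new C9 centre forms unselectively and is erased in step 11.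

Step 5
Reactants: 9 the C9 carbinol
Product: 10 triethylsilyl ether of 9
Conditions: Et3SiCl, imidazole, DMAP (cat.), DMF, rt
Reagents that add atoms: chlorotriethylsilane, CC[Si](Cl)(CC)CC
Why: Silylation of the secondary alcohol protects C9 against Pd(OAc)2, amide base and hydride in steps 6–8.

Step 6
Reactants: 10 triethylsilyl ether of 9
Product: 11 5-(but-3-en-1-yl)-4-methyl-4-[3-(2-methyl-1,3-dioxolan-2-yl)-1-(triethylsilyloxy)propyl]cyclohex-2-en-1-one (ring A Δ1-3-ketone; ring configuration as in 6)
Conditions: Pd(OAc)2 (1.1 eq), MeCN, 40 °C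
Reagents that add atoms: none
Why: Saegusa–Ito oxidation: the regiodefined Δ2 silyl enol ether gives a C2 palladium enolate whose only β-hydrogens are on C1, so the Δ1-3-ketone should form regiospecifically.

Step 7
Reactants: 11 the ring A Δ1-3-ketone
Product: 13 5-(but-3-en-1-yl)-4,6,6-trimethyl-4-[3-(2-methyl-1,3-dioxolan-2-yl)-1-(triethylsilyloxy)propyl]cyclohex-2-en-1-one (C4 gem-dimethyl enone), via monomethyl enone 12 (not isolated)
Conditions: LiN(i-Pr)2, THF, −78 °C; MeI; then LiN(i-Pr)2, −78 °C; MeI, DMPU, −78 → 0 °C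
Reagents that add atoms: iodomethane, CI
Why: α'-Enolate alkylation: C4 is the only enolisable position (C2 is vinylic, the γ-carbon C10 is quaternary), so two deprotonation/methylation cycles should install C18 and C19 without regiochemical ambiguity.

Step 8
Reactants: 13 the C4 gem-dimethyl enone
Product: 15 5-(but-3-en-1-yl)-4,6,6-trimethyl-4-[3-(2-methyl-1,3-dioxolan-2-yl)-1-(triethylsilyloxy)propyl]cyclohex-1-en-1-yl trifluoromethanesulfonate (Δ2 enol triflate at C3), via lithium enolate 14 (not isolated)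
Conditions: LiBH(s-Bu)3, THF, −78 °C; then PhN(SO2CF3)2, −78 °C → rt
Reagents that add atoms: N-phenylbis(trifluoromethanesulfonimide), O=S(=O)(N(c1ccccc1)S(=O)(=O)C(F)(F)F)C(F)(F)F
Why: Conjugate hydride reduction of a β-unsubstituted cyclohexenone whose carbonyl is shielded by the gem-dimethyl group should give the Δ2 enolate regiospecifically, and O-sulfonylation fixes it as the enol triflate.

Step 9
Reactants: 15 the Δ2 enol triflate
Product: 16 triethyl{1-[(1S,6S)-6-(but-3-en-1-yl)-1,5,5-trimethylcyclohex-3-en-1-yl]-3-(2-methyl-1,3-dioxolan-2-yl)propoxy}silane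
Conditions: Pd(OAc)2 (5 mol%), PPh3 (10 mol%), HCO2H, Bu3N, DMF, 60 °C
Reagents that add atoms: none
Why: Palladium-catalysed formate reduction of an enol triflate (oxidative addition to zerovalent palladium, formate-to-hydride exchange, reductive elimination) should replace the triflate by hydrogen and leave the Δ2 alkene in place.

Step 10
Reactants: 16 the Δ2 silyl ether
Product: 17 1-[(1S,6S)-6-(but-3-en-1-yl)-1,5,5-trimethylcyclohex-3-en-1-yl]-3-(2-methyl-1,3-dioxolan-2-yl)propan-1-ol
Conditions: Bu4NF, THF, rt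
Reagents that add atoms: none
Why: Fluoride-induced cleavage of the triethylsilyl ether; ketal and both alkenes are untouched.

Step 11
Reactants: 17 the C9 carbinol
Product: 18 1-[(1S,6S)-6-(but-3-en-1-yl)-1,5,5-trimethylcyclohex-3-en-1-yl]-3-(2-methyl-1,3-dioxolan-2-yl)propan-1-one
Conditions: Dess–Martin periodinane, NaHCO3, CH2Cl2, rt
Reagents that add atoms: none
Why: Dess–Martin oxidation of the hindered secondary alcohol under buffered conditions that keep the dioxolane should give the C9 ketone and remove the C9 stereocentre.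

Step 12
Reactants: 18 the C9 ketone; 19 phenyl vinyl sulfone
Product: 20 3-(2-methyl-1,3-dioxolan-2-yl)-1-{(1S,6S)-1,5,5-trimethyl-6-[(3E)-4-(phenylsulfonyl)but-3-en-1-yl]cyclohex-3-en-1-yl}propan-1-one
Conditions: 19 (3 eq), second-generation Hoveyda–Grubbs catalyst RuCl2(SIMes)(=CH–C6H4-2-O-i-Pr) (5 mol%), CH2Cl2, 40 °C
Reagents that add atoms: none
Why: Olefin cross-metathesis of the monosubstituted alkene with excess electron-poor vinyl sulfone, which does not homodimerise, should give the (E)-vinyl sulfone; the unstrained Δ2 alkene next to the C4 quaternary centre is inert.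

Step 13
Reactants: 20 the (E)-vinyl sulfone ketone
Product: 21 9β-hydroxy-17-(phenylsulfonyl)-14,15-dinorlabd-2-en-13-one ethylene ketal (side chain 9α, 8α-CH2SO2Ph, 5α-H, 10β-CH3)
Conditions: SmI2 (3 eq), HMPA (12 eq), t-BuOH (3 eq), THF, −78 → 0 °C, slow addition of 20
Reagents that add atoms: none
Why: Electron transfer from divalent samarium, made strongly reducing by HMPA, gives the C9 ketyl, which adds to C8, the β-carbon of the vinyl sulfone; the α-sulfonyl radical takes a second electron and the carbanion is protonated by t-BuOH. The closest known reaction type is the SmI2–HMPA ketyl–olefin cyclisation onto electron-poor alkenes. Ring B closes in the 6-exo-trig mode through a chair transition state that is trans-fused to ring A, because the ketone on C10 and the sulfone arm on C5 are trans-diequatorial. C8 is controlled by the sulfonylmethyl carbon taking the equatorial α position, which avoids a syn-diaxial clash with the C10 methyl; C9 is controlled by the HMPA-solvated O–Sm group taking the equatorial β site trans to that arm, the usual anti outcome of such cyclisations, which leaves the unbranched C11 chain axial on the α face where it meets only H-5 and H-7. The step needs chemoselectivity (one ketyl, ring closure faster than reduction to the carbinol) and face selectivity at C9: the C13 carbonyl is masked as a dioxolane, the Δ2 alkene is unactivated and out of reach, and the sulfone makes C8 a fast radical acceptor.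

Step 14
Reactants: 21 the ring B sulfone
Product: 22 9β-hydroxy-14,15-dinorlabd-2-en-13-one ethylene ketal (side chain 9α, 8α-CH3)
Conditions: Mg, MeOH, 50 °C
Reagents that add atoms: none
Why: Reductive desulfonylation (electron transfer to the aryl sulfone, C–S cleavage, protonation by methanol) should convert CH2SO2Ph into the C17 methyl without touching C8.

Step 15
Reactants: 22 the Δ2 ketal
Product: 24 2α,3α,9β-trihydroxy-14,15-dinorlabdan-13-one (side chain 9α, 8α-CH3), via triol ketal 23 (not isolated)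
Conditions: OsO4 (5 mol%), NMO, THF/H2O, rt; NaHSO3; then 1 M HCl, rt
Reagents that add atoms: osmium tetroxide, O=[Os](=O)(=O)=O; N-methylmorpholine N-oxide, C[N+]1([O-])CCOCC1; water, O
Why: Upjohn syn-dihydroxylation from the α face of Δ2, the only alkene present (the β face is blocked by the axial C10 and C4β methyls), should set C2 and C3 as the 2α,3α-diol; acidifying the aqueous THF then hydrolyses the dioxolane, acetone being avoided so that the cis-diol does not become an acetonide.

Step 16
Reactants: 24 the trihydroxy ketone; 25 trimethyl phosphonoacetate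
Product: 27 methyl (13E)-2α,3α,9β-trihydroxylabd-13-en-15-oate (side chain 9α, 8α-CH3), via sodium phosphonate 26 (not isolated)
Conditions: 25 (4 eq), NaH (3.6 eq), THF, 0 °C; then 24, 0 → 50 °C
Reagents that add atoms: none
Why: Horner–Wadsworth–Emmons olefination of the methyl ketone, which reacts through its open form although it equilibrates with the 9,13-hemiketal; the phosphonate is kept in excess over NaH so that no strong base deprotonates the hydroxyls (suppressing 9-O conjugate addition), and the E enoate should be the major isomer because the larger C12 chain sits trans to the ester, the minor Z isomer being removed by chromatography.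

Step 17
Reactants: 27 the trihydroxy enoate
Product: 28 methyl (13E)-2α-acetoxy-3α,9β-dihydroxylabd-13-en-15-oate (CNP0135744.1)
Conditions: Ac2O (1.1 eq), pyridine, 0 °C
Reagents that add atoms: acetic anhydride, CC(=O)OC(C)=O
Why: Selective acylation: the equatorial 2α-hydroxyl should react far faster than the axial 3α-hydroxyl next to the gem-dimethyl group and the tertiary 9-hydroxyl, so one equivalent of anhydride gives the 2-monoacetate.

Compound list

1 | pent-4-enal | C=CCCC=O | starting material
2 | 2-(triphenyl-λ5-phosphanylidene)propanal | CC(C=O)=P(c1ccccc1)(c1ccccc1)c1ccccc1 | starting material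
3 | (2E)-2-methylhepta-2,6-dienal | C=CCC/C=C(\C)C=O | intermediate
4 | but-3-en-2-one | CC(=O)C=C | starting material
5 | 2-(triisopropylsilyloxy)buta-1,3-diene | C=CC(=C)O[Si](C(C)C)(C(C)C)C(C)C | intermediate
6 | (1S,6S)-6-(but-3-en-1-yl)-1-methyl-4-(triisopropylsilyloxy)cyclohex-3-ene-1-carbaldehyde | O=C[C@@]1(C)CC=C(O[Si](C(C)C)(C(C)C)C(C)C)C[C@@H]1CCC=C | intermediate
7 | 2-(2-bromoethyl)-2-methyl-1,3-dioxolane | CC1(CCBr)OCCO1 | starting material
8 | [2-(2-methyl-1,3-dioxolan-2-yl)ethyl]magnesium bromide | CC1(CC[Mg]Br)OCCO1 | intermediate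
9 | 1-[(1S,6S)-6-(but-3-en-1-yl)-1-methyl-4-(triisopropylsilyloxy)cyclohex-3-en-1-yl]-3-(2-methyl-1,3-dioxolan-2-yl)propan-1-ol (C9 epimers) | CC1(CCC(O)[C@@]2(C)CC=C(O[Si](C(C)C)(C(C)C)C(C)C)C[C@@H]2CCC=C)OCCO1 | intermediate
10 | triethylsilyl ether of 9 | CC1(CCC(O[Si](CC)(CC)CC)[C@@]2(C)CC=C(O[Si](C(C)C)(C(C)C)C(C)C)C[C@@H]2CCC=C)OCCO1 | intermediate
11 | 5-(but-3-en-1-yl)-4-methyl-4-[3-(2-methyl-1,3-dioxolan-2-yl)-1-(triethylsilyloxy)propyl]cyclohex-2-en-1-one (ring configuration as in 6) | CC1(CCC(O[Si](CC)(CC)CC)[C@@]2(C)C=CC(=O)C[C@@H]2CCC=C)OCCO1 | intermediate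
12 | 6-methyl derivative of 11 (C4 epimers) | CC1(CCC(O[Si](CC)(CC)CC)[C@@]2(C)C=CC(=O)C(C)[C@@H]2CCC=C)OCCO1 | intermediate
13 | 5-(but-3-en-1-yl)-4,6,6-trimethyl-4-[3-(2-methyl-1,3-dioxolan-2-yl)-1-(triethylsilyloxy)propyl]cyclohex-2-en-1-one | CC1(CCC(O[Si](CC)(CC)CC)[C@@]2(C)C=CC(=O)C(C)(C)[C@@H]2CCC=C)OCCO1 | intermediate
14 | lithium Δ2-enolate from conjugate reduction of 13 | CC1(CCC(O[Si](CC)(CC)CC)[C@@]2(C)CC=C([O-])C(C)(C)[C@@H]2CCC=C)OCCO1.[Li+] | intermediate
15 | 5-(but-3-en-1-yl)-4,6,6-trimethyl-4-[3-(2-methyl-1,3-dioxolan-2-yl)-1-(triethylsilyloxy)propyl]cyclohex-1-en-1-yl trifluoromethanesulfonate | CC1(CCC(O[Si](CC)(CC)CC)[C@@]2(C)CC=C(OS(=O)(=O)C(F)(F)F)C(C)(C)[C@@H]2CCC=C)OCCO1 | intermediate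
16 | triethyl{1-[(1S,6S)-6-(but-3-en-1-yl)-1,5,5-trimethylcyclohex-3-en-1-yl]-3-(2-methyl-1,3-dioxolan-2-yl)propoxy}silane | CC1(CCC(O[Si](CC)(CC)CC)[C@@]2(C)CC=CC(C)(C)[C@@H]2CCC=C)OCCO1 | intermediate
17 | 1-[(1S,6S)-6-(but-3-en-1-yl)-1,5,5-trimethylcyclohex-3-en-1-yl]-3-(2-methyl-1,3-dioxolan-2-yl)propan-1-ol | CC1(CCC(O)[C@@]2(C)CC=CC(C)(C)[C@@H]2CCC=C)OCCO1 | intermediate
18 | 1-[(1S,6S)-6-(but-3-en-1-yl)-1,5,5-trimethylcyclohex-3-en-1-yl]-3-(2-methyl-1,3-dioxolan-2-yl)propan-1-one | CC1(CCC(=O)[C@@]2(C)CC=CC(C)(C)[C@@H]2CCC=C)OCCO1 | intermediate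
19 | phenyl vinyl sulfone | C=CS(=O)(=O)c1ccccc1 | starting material
20 | 3-(2-methyl-1,3-dioxolan-2-yl)-1-{(1S,6S)-1,5,5-trimethyl-6-[(3E)-4-(phenylsulfonyl)but-3-en-1-yl]cyclohex-3-en-1-yl}propan-1-one | CC1(CCC(=O)[C@@]2(C)CC=CC(C)(C)[C@@H]2CC/C=C/S(=O)(=O)c2ccccc2)OCCO1 | intermediate
21 | 9β-hydroxy-17-(phenylsulfonyl)-14,15-dinorlabd-2-en-13-one ethylene ketal (side chain 9α, 8α-CH2SO2Ph) | CC1(OCCO1)CC[C@]2(O)[C@H](CS(=O)(=O)c3ccccc3)CC[C@H]3C(C)(C)C=CC[C@@]32C | intermediate
22 | 9β-hydroxy-14,15-dinorlabd-2-en-13-one ethylene ketal (side chain 9α, 8α-CH3) | CC1(OCCO1)CC[C@]2(O)[C@H](C)CC[C@H]3C(C)(C)C=CC[C@@]32C | intermediate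
23 | 2α,3α,9β-trihydroxy-14,15-dinorlabdan-13-one ethylene ketal | CC1(OCCO1)CC[C@]2(O)[C@H](C)CC[C@H]3C(C)(C)[C@H](O)[C@H](O)C[C@@]32C | intermediate
24 | 2α,3α,9β-trihydroxy-14,15-dinorlabdan-13-one | CC(=O)CC[C@]1(O)[C@H](C)CC[C@H]2C(C)(C)[C@H](O)[C@H](O)C[C@@]21C | intermediate
25 | trimethyl phosphonoacetate | COC(=O)CP(=O)(OC)OC | starting material
26 | sodium salt of trimethyl phosphonoacetate | COC(=O)[CH-]P(=O)(OC)OC.[Na+] | intermediate
27 | methyl (13E)-2α,3α,9β-trihydroxylabd-13-en-15-oate (side chain 9α, 8α-CH3) | COC(=O)/C=C(\C)CC[C@]1(O)[C@H](C)CC[C@H]2C(C)(C)[C@H](O)[C@H](O)C[C@@]21C | intermediate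
28 | methyl (13E)-2α-acetoxy-3α,9β-dihydroxylabd-13-en-15-oate (side chain 9α, 8α-CH3) | COC(=O)/C=C(\C)CC[C@]1(O)[C@H](C)CC[C@H]2C(C)(C)[C@H](O)[C@H](OC(C)=O)C[C@@]21C | target

Total step count: 17. Longest linear sequence: 16 steps (steps 1 and 3–17, from pent-4-enal).

Steps most likely to fail

Step 13. The ketyl or the vinyl sulfone may be reduced before the C8–C9 bond forms, or facial control at C9 may erode because the side chain is asked to go axial.

Step 3. The trisubstituted enal may add sluggishly, so that uncatalysed background reaction or acid-induced loss of the diene erodes enantiofacial control. The fallback moves the stereocontrol onto the diene as a chiral auxiliary in a thermal cycloaddition; it sets out from 3 and comes back at 11.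
- (2S,5S)-2,5-Diphenylpyrrolidine and 4-methoxybut-3-en-2-one should give the enaminone F1.
- KN(SiMe3)2/t-BuMe2SiCl should give the chiral aminosilyloxy diene F2.
- Cycloaddition with 3 (PhMe, 0 → 40 °C) should give the endo adduct F3; the amine antipode is used if the sense proves opposite.
- Grignard reagent 8 should give the carbinol F4.
- Dilute HF in MeCN at 0 °C should expel the amine and unveil the hydroxy enone F5, and Et3SiCl/imidazole should convert it into 11.

Step 8. Hydride delivery to the neopentyl C1 may be incomplete, 1,2-reduction may compete, or the enolate flanked by the C4 quaternary centre may resist O-sulfonylation. The fallback is a reductive 1,3-transposition that needs neither the enolate nor the triflate; it sets out from 13 and comes back at 16.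
- TsNHNH2 (THF, 60 °C) should give the enone tosylhydrazone F6.
- Catecholborane, then NaOAc·3H2O in refluxing CHCl3, should reduce the C=N bond, expel sulfinate and lose dinitrogen from the allylic diazene by a retro-ene shift, placing hydrogen on C1 and the double bond at C2=C3.

Further compounds

F1 | step 3 | (3E)-4-[(2S,5S)-2,5-diphenylpyrrolidin-1-yl]but-3-en-2-one | CC(=O)/C=C/N1[C@H](c2ccccc2)CC[C@H]1c1ccccc1
F2 | step 3 | (2S,5S)-1-[(1E)-3-(tert-butyldimethylsilyloxy)buta-1,3-dien-1-yl]-2,5-diphenylpyrrolidine | C=C(O[Si](C)(C)C(C)(C)C)/C=C/N1[C@H](c2ccccc2)CC[C@H]1c1ccccc1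
F3 | step 3 | endo cycloadduct: 6-(but-3-en-1-yl)-4-(tert-butyldimethylsilyloxy)-2-[(2S,5S)-2,5-diphenylpyrrolidin-1-yl]-1-methylcyclohex-3-ene-1-carbaldehyde | O=C[C@@]1(C)[C@@H](N2[C@H](c3ccccc3)CC[C@H]2c2ccccc2)C=C(O[Si](C)(C)C(C)(C)C)C[C@@H]1CCC=C
F4 | step 3 | Grignard adduct of F3 (C9 epimers) | CC1(CCC(O)[C@@]2(C)[C@@H](N3[C@H](c4ccccc4)CC[C@H]3c3ccccc3)C=C(O[Si](C)(C)C(C)(C)C)C[C@@H]2CCC=C)OCCO1
F5 | step 3 | 5-(but-3-en-1-yl)-4-[1-hydroxy-3-(2-methyl-1,3-dioxolan-2-yl)propyl]-4-methylcyclohex-2-en-1-one | CC1(CCC(O)[C@@]2(C)C=CC(=O)C[C@@H]2CCC=C)OCCO1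
F6 | step 8 | 4-methylbenzenesulfonylhydrazone of 13 | CC1(CCC(O[Si](CC)(CC)CC)[C@@]2(C)C=CC(=NNS(=O)(=O)c3ccc(C)cc3)C(C)(C)[C@@H]2CCC=C)OCCO1
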